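**Plan**

1. Cuts, in retrosynthetic order: C14–C15 next to the ether oxygen (alkenyl metal + α-chloro ether on the eudesmane C4' oxygen); the C13 methyl/C13≡C14 unit (carboalumination of an alkyne made from a methyl ketone); the labdane C4–C5 and C9–C10 bonds (one oxidative radical cascade); C1–C2 (dianion alkylation).
2. Enabling feature: labdane C4 carries CH3 and CO2H next to C3, and the methyl-bearing C10 and C8 follow in head-to-tail isoprenoid spacing. A C4 radical of an α-methyl β-keto ester (temporary C3 ketone) can therefore close ring A (C4–C5) and then ring B (C10–C9; ring C5–C6–C7–C8–C9–C10), and the C8 radical ends as the C8=C17 methylene.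
3. Forward order: eudesmane half from (+)-β-eudesmol (rings bought, C4'–O installed, O–CH2Cl handle made); acyclic labdane precursor from (E)-geranylacetone and a (−)-8-phenylmenthyl keto ester; bicyclisation (ring A, then ring B as the last ring formed); removal of the helpers (auxiliary ester, C3 oxygen, C13 ketal); side chain and ether union; oxidation of C19 to the acid.
4. Stereochemistry: C4, C5, C9, C10 from the chair–chair closure of the E,E-diene, with the face set by the auxiliary; 13E from syn-carbometalation; C5', C7', C10' from β-eudesmol; C4' from α-face epoxidation and hydride opening.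

Key step: step 10

Assumptions: (+)-β-eudesmol, (E)-geranylacetone (pure E isomer) and (−)-8-phenylmenthol are bought; labdane and eudesmane numbering is used, eudesmane atoms primed. The sense of induction by the auxiliary in step 10 is assigned from a stacking model and by analogy with related auxiliary-controlled closures, not from a result on this substrate.

**Route**

Step 1
Reactants: 1 (+)-β-eudesmol
Product: 2 β-eudesmol 11'-O-triethylsilyl ether
Conditions: TESOTf, 2,6-lutidine, CH2Cl2, 0 °C
Reagents that add atoms: triethylsilyl trifluoromethanesulfonate CC[Si](CC)(CC)OS(=O)(=O)C(F)(F)F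
Why: Silyl triflate silylation of the only hydroxyl (tertiary C11') masks it, so that the C4' oxygen introduced next is the only free one.

Step 2
Reactants: 2 β-eudesmol 11'-O-triethylsilyl ether
Product: 3 4'α,15'-epoxy-11'-(triethylsilyloxy)eudesmane
Conditions: mCPBA, NaHCO3, CH2Cl2, 0 °C
Reagents that add atoms: 3-chloroperoxybenzoic acid O=C(OO)c1cccc(Cl)c1
Why: Prilezhaev epoxidation of the exocyclic C4'=C15' alkene should occur from the α face, because the β face is blocked by the syn-axial C10' methyl, and this sets the C4'–O bond α (equatorial).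

Step 3
Reactants: 3 4'α,15'-epoxy-11'-(triethylsilyloxy)eudesmane
Product: 4 11'-(triethylsilyloxy)eudesman-4'α-ol (cryptomeridiol 11'-TES ether)
Conditions: LiAlH4, THF, reflux
Reagents that add atoms: none
Why: SN2 hydride opening of the 1,1-disubstituted epoxide at its primary carbon turns C15' into the 4'β-methyl and leaves the C4'–O bond, and so the C4' configuration, untouched.

Step 4
Reactants: 4 11'-(triethylsilyloxy)eudesman-4'α-ol
Product: 5 4'α-(methylthiomethoxy)-11'-(triethylsilyloxy)eudesmane
Conditions: DMSO, Ac2O, AcOH, rt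
Reagents that add atoms: dimethyl sulfoxide CS(C)=O
Why: Pummerer-type methylthiomethylation uses a small thionium electrophile, the standard way to etherify a hindered tertiary alcohol, with retention at C4'.

Step 5
Reactants: 6 (E)-geranylacetone
Product: 7 2-[(3E)-4,8-dimethylnona-3,7-dien-1-yl]-2-methyl-1,3-dioxolane
Conditions: ethylene glycol, PPTS (cat.), benzene, reflux (Dean–Stark)
Reagents that add atoms: ethylene glycol OCCO
Why: Acid-catalysed ketalisation masks the future C13 carbonyl for the enolate and radical chemistry ahead.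

Step 6
Reactants: 7 geranylacetone dioxolane
Product: 8 (2E,6E)-2,6-dimethyl-9-(2-methyl-1,3-dioxolan-2-yl)nona-2,6-dien-1-ol
Conditions: SeO2 (cat.), t-BuOOH, salicylic acid (cat.), CH2Cl2, 0 °C to rt
Reagents that add atoms: tert-butyl hydroperoxide CC(C)(C)OO (oxygen delivered through catalytic selenium dioxide O=[Se]=O)
Why: SeO2/t-BuOOH allylic oxidation (ene reaction, then [2,3]-sigmatropic shift) attacks the terminal, most electron-rich trisubstituted alkene at its E-methyl group and should give the (E)-allylic alcohol.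

Step 7
Reactants: 8 (2E,6E)-allylic alcohol
Product: 9 2-[(3E,7E)-9-bromo-4,8-dimethylnona-3,7-dien-1-yl]-2-methyl-1,3-dioxolane
Conditions: CBr4, PPh3, CH2Cl2, 0 °C
Reagents that add atoms: carbon tetrabromide BrC(Br)(Br)Br
Why: Appel bromination of the primary allylic alcohol is neutral and should spare the ketal and the alkene geometry.

Step 8
Reactants: 10 (−)-8-phenylmenthol; 11 ethyl 2-methyl-3-oxobutanoate
Product: 12 (−)-8-phenylmenthyl 2-methyl-3-oxobutanoate (epimers at C2)
Conditions: DMAP (cat.), toluene, reflux with removal of EtOH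
Reagents that add atoms: none
Why: DMAP-catalysed transesterification of a β-keto ester (through the acylketene) attaches the chiral auxiliary to the carbon that becomes C19.

Step 9
Reactants: 12 (−)-8-phenylmenthyl 2-methyl-3-oxobutanoate; 9 allylic bromide
Product: 13 (−)-8-phenylmenthyl (6E,10E)-2,6,10-trimethyl-13-(2-methyl-1,3-dioxolan-2-yl)-3-oxotrideca-6,10-dienoate (epimers at C2)
Conditions: LDA (2.1 equiv), THF, −78 to 0 °C; then 9, 0 °C
Reagents that add atoms: none
Why: γ-Alkylation of the β-keto ester dianion (SN2 of the more reactive terminal carbanion on the allylic bromide) forms the C1–C2 bond and completes the E,E-polyene.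

Step 10
Reactants: 13 polyene α-methyl β-keto ester
Product: 14 (−)-8-phenylmenthyl 13,13-ethylenedioxy-3-oxo-14,15-dinorlabd-8(17)-en-19-oate (4β-ester, 4α-CH3, 5α-H, 9α-H, 10β-CH3)
Conditions: Mn(OAc)3·2H2O (2.2 equiv), Cu(OAc)2·H2O (1 equiv), degassed EtOH, rt
Reagents that add atoms: none
Why: Mn(III) oxidises the enolised α-methyl β-keto ester to the electrophilic C4 radical, which adds 6-endo-trig to the C5=C10 alkene to close ring A; the resulting tertiary C10 radical adds 6-endo-trig to C9 of the C8=C9 alkene to close ring B, and the tertiary C8 radical is oxidised by Cu(II) through an alkylcopper(III) species that loses the least hindered β-hydrogen (C17) to give the exocyclic methylene. The closest known reaction type is the Mn(OAc)3/Cu(OAc)2 oxidative free-radical polycyclisation of α-methyl β-keto ester polyenes, including its 8-phenylmenthyl ester variant. Both rings close through chair transition states of the E,E-diene, which makes the A/B fusion trans (5α-H, 10β-CH3) and puts the C9 chain equatorial (9α-H); the free radical reacts with the ester anti to the ketone oxygen, which places the ester axial at C4, cis to the C10 methyl. The absolute sense comes from the auxiliary: its phenyl ring stacks over one face of the planar dicarbonyl radical and C5 should bond to the open face. The step needs 6-endo over 5-exo closure (secured by the trisubstituted alkenes, which give tertiary radicals), exocyclic over endocyclic alkene formation (Cu(II) elimination) and survival of the dioxolane (EtOH in place of AcOH); the cascade stops at C8 because the next carbon unit is a saturated ketal and not an alkene.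

Step 11
Reactants: 14 bicyclic keto ester
Product: 15 13,13-ethylenedioxy-14,15-dinorlabd-8(17)-ene-3β,19-diol
Conditions: LiAlH4, THF, 0 °C to reflux
Reagents that add atoms: none
Why: Hydride reduction cleaves the hindered auxiliary ester to the C19 primary alcohol (auxiliary recovered) and reduces the C3 ketone, mainly from the α face to the equatorial 3β-alcohol, a centre that is removed in step 14.

Step 12
Reactants: 15 3β,19-diol
Product: 16 19-(tert-butyldimethylsilyloxy)-13,13-ethylenedioxy-14,15-dinorlabd-8(17)-en-3β-ol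
Conditions: TBSCl (1.1 equiv), imidazole, DMF, 0 °C
Reagents that add atoms: tert-butyldimethylsilyl chloride CC(C)(C)[Si](C)(C)Cl
Why: Silylation should select the primary C19 hydroxyl over the secondary C3 hydroxyl flanked by the quaternary C4.

Step 13
Reactants: 16 19-O-TBS 3β-alcohol
Product: 17 O-[19-(tert-butyldimethylsilyloxy)-13,13-ethylenedioxy-14,15-dinorlabd-8(17)-en-3β-yl] 1H-imidazole-1-carbothioate
Conditions: 1,1'-thiocarbonyldiimidazole, DMAP (cat.), ClCH2CH2Cl, 80 °C
Reagents that add atoms: 1,1'-thiocarbonyldiimidazole S=C(n1ccnc1)n1ccnc1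
Why: Neutral thioacylation of the hindered secondary alcohol prepares the Barton–McCombie deoxygenation without an alkoxide, which could cause 1,3-silyl migration.

Step 14
Reactants: 17 3β-thiocarbonylimidazolide
Product: 18 19-(tert-butyldimethylsilyloxy)-13,13-ethylenedioxy-14,15-dinorlabd-8(17)-ene
Conditions: Bu3SnH, AIBN (cat.), toluene, 110 °C
Reagents that add atoms: none
Why: Barton–McCombie radical deoxygenation removes the helper oxygen at C3; the secondary C3 radical has no alkene within cyclisation range and is simply reduced.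

Step 15
Reactants: 18 3-deoxy ketal
Product: 19 19-(tert-butyldimethylsilyloxy)-14,15-dinorlabd-8(17)-en-13-one
Conditions: PPTS, acetone–H2O, 60 °C
Reagents that add atoms: water O
Why: Mild acid-catalysed ketal hydrolysis frees the C13 methyl ketone while the neopentyl TBS ether and the exocyclic alkene should survive.

Step 16
Reactants: 19 methyl ketone
Product: 21 19-(tert-butyldimethylsilyloxy)-15,16-dinorlabd-8(17)-en-13-yne, via enol phosphate 20 (not isolated)
Conditions: LDA (1.1 equiv), THF, −78 °C; ClP(O)(OEt)2, −78 °C to rt; LDA (2.3 equiv), −78 °C to rt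
Reagents that add atoms: none
Why: Kinetic deprotonation at the methyl group, O-phosphorylation and base-induced β-elimination of the enol phosphate convert the methyl ketone into the terminal alkyne (the former methyl carbon becomes C14).

Step 17
Reactants: 5 methylthiomethyl ether
Product: 22 4'α-(chloromethoxy)-11'-(triethylsilyloxy)eudesmane
Conditions: SO2Cl2, CH2Cl2, −78 to 0 °C; volatiles removed, crude used at once
Reagents that add atoms: sulfuryl chloride O=S(=O)(Cl)Cl
Why: Chlorinolysis of the O,S-acetal (S-chlorination, then loss of the sulfenyl chloride from the chlorosulfonium ion) gives the α-chloro ether, which carries C15 as an electrophile on the C4' oxygen.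

Step 18
Reactants: 21 terminal alkyne; 22 chloromethyl ether
Product: 25 19-O-TBS 15-O-[11'-(triethylsilyloxy)eudesman-4'α-yl] labda-8(17),13E-diene-15,19-diol, via alkenylalane 23 (not isolated), via lithium alanate 24 (not isolated)
Conditions: Me3Al (2 equiv), Cp2ZrCl2 (0.2 equiv), CH2Cl2, rt; volatiles removed; hexane–THF, n-BuLi (1 equiv), −78 °C; then 22, −78 to 0 °C
Reagents that add atoms: trimethylaluminium C[Al](C)C
Why: Zr-catalysed Negishi carboalumination adds CH3 and Al syn across the alkyne with Al at the terminus, which fixes the 13E geometry; after ate-complex formation the alkenyl group displaces chloride from the α-chloro ether, forming C14–C15 and thereby the tertiary allylic ether without any substitution at the hindered C4' oxygen.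

Step 19
Reactants: 25 bis-silyl ether
Product: 26 15-O-(11'-hydroxyeudesman-4'α-yl) labda-8(17),13E-diene-15,19-diol
Conditions: TBAF, THF, rt to 50 °C
Reagents that add atoms: none
Why: Fluoride-mediated desilylation removes the C19 TBS and C11' TES ethers in one operation; the allylic ether and alkenes are inert to fluoride.

Step 20
Reactants: 26 diol
Product: 27 15-(11'-hydroxyeudesman-4'α-yloxy)labda-8(17),13E-dien-19-al
Conditions: Dess–Martin periodinane, NaHCO3, CH2Cl2, 0 °C to rt
Reagents that add atoms: none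
Why: Dess–Martin oxidation converts the primary neopentyl alcohol to the aldehyde; the tertiary alcohol cannot be oxidised and C4 is quaternary, so nothing can epimerise.

Step 21
Reactants: 27 aldehyde
Product: 28 15-(11'-hydroxyeudesman-4'α-yloxy)labda-8(17),13E-dien-19-oic acid (CNP0156875.1)
Conditions: NaClO2, NaH2PO4, 2-methyl-2-butene, t-BuOH–H2O, rt
Reagents that add atoms: sodium chlorite [Na+].[O-]Cl=O
Why: Pinnick oxidation takes the hindered aldehyde to the acid under weakly acidic conditions, with the alkene scavenger protecting the two alkenes from hypochlorite.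

**Compound list**

1 | (+)-β-eudesmol (5'α-H, 7'β-(2-hydroxypropan-2-yl), 10'β-CH3) | C=C1CCC[C@]2(C)CC[C@@H](C(C)(C)O)C[C@H]21 | starting material
2 | β-eudesmol 11'-O-triethylsilyl ether | C=C1CCC[C@]2(C)CC[C@@H](C(C)(C)O[Si](CC)(CC)CC)C[C@H]21 | intermediate
3 | 4'α,15'-epoxy-11'-(triethylsilyloxy)eudesmane (oxirane O α, CH2 β) | O1C[C@]12CCC[C@]3(C)CC[C@@H](C(C)(C)O[Si](CC)(CC)CC)C[C@H]32 | intermediate
4 | 11'-(triethylsilyloxy)eudesman-4'α-ol (4'α-OH, 4'β-CH3) | O[C@]1(C)CCC[C@]2(C)CC[C@@H](C(C)(C)O[Si](CC)(CC)CC)C[C@H]21 | intermediate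
5 | 4'α-(methylthiomethoxy)-11'-(triethylsilyloxy)eudesmane | CSCO[C@]1(C)CCC[C@]2(C)CC[C@@H](C(C)(C)O[Si](CC)(CC)CC)C[C@H]21 | intermediate
6 | (E)-geranylacetone, (5E)-6,10-dimethylundeca-5,9-dien-2-one | CC(C)=CCC/C(C)=C/CCC(C)=O | starting material
7 | 2-[(3E)-4,8-dimethylnona-3,7-dien-1-yl]-2-methyl-1,3-dioxolane | CC(C)=CCC/C(C)=C/CCC1(C)OCCO1 | intermediate
8 | (2E,6E)-2,6-dimethyl-9-(2-methyl-1,3-dioxolan-2-yl)nona-2,6-dien-1-ol | OC/C(C)=C/CC/C(C)=C/CCC1(C)OCCO1 | intermediate
9 | 2-[(3E,7E)-9-bromo-4,8-dimethylnona-3,7-dien-1-yl]-2-methyl-1,3-dioxolane | BrC/C(C)=C/CC/C(C)=C/CCC1(C)OCCO1 | intermediate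
10 | (−)-8-phenylmenthol, (1R,2S,5R)-5-methyl-2-(2-phenylpropan-2-yl)cyclohexan-1-ol | O[C@H]1[C@H](C(C)(C)c2ccccc2)CC[C@@H](C)C1 | starting material
11 | ethyl 2-methyl-3-oxobutanoate (racemic) | CCOC(=O)C(C)C(C)=O | starting material
12 | (−)-8-phenylmenthyl 2-methyl-3-oxobutanoate (epimers at C2) | CC(=O)C(C)C(=O)O[C@H]1[C@H](C(C)(C)c2ccccc2)CC[C@@H](C)C1 | intermediate
13 | (−)-8-phenylmenthyl (6E,10E)-2,6,10-trimethyl-13-(2-methyl-1,3-dioxolan-2-yl)-3-oxotrideca-6,10-dienoate (epimers at C2) | CC(C(=O)CC/C(C)=C/CC/C(C)=C/CCC1(C)OCCO1)C(=O)O[C@H]2[C@H](C(C)(C)c3ccccc3)CC[C@@H](C)C2 | intermediate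
14 | (−)-8-phenylmenthyl 13,13-ethylenedioxy-3-oxo-14,15-dinorlabd-8(17)-en-19-oate (4β-ester, 5α-H, 9α-H, 10β-CH3) | C=C1CC[C@@H]2[C@](C)(CCC(=O)[C@]2(C)C(=O)O[C@H]3[C@H](C(C)(C)c4ccccc4)CC[C@@H](C)C3)[C@H]1CCC1(C)OCCO1 | intermediate
15 | 13,13-ethylenedioxy-14,15-dinorlabd-8(17)-ene-3β,19-diol | C=C1CC[C@@H]2[C@](C)(CC[C@H](O)[C@]2(C)CO)[C@H]1CCC1(C)OCCO1 | intermediate
16 | 19-(tert-butyldimethylsilyloxy)-13,13-ethylenedioxy-14,15-dinorlabd-8(17)-en-3β-ol | C=C1CC[C@@H]2[C@](C)(CC[C@H](O)[C@]2(C)CO[Si](C)(C)C(C)(C)C)[C@H]1CCC1(C)OCCO1 | intermediate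
17 | O-[19-(tert-butyldimethylsilyloxy)-13,13-ethylenedioxy-14,15-dinorlabd-8(17)-en-3β-yl] 1H-imidazole-1-carbothioate | C=C1CC[C@@H]2[C@](C)(CC[C@H](OC(=S)n3ccnc3)[C@]2(C)CO[Si](C)(C)C(C)(C)C)[C@H]1CCC1(C)OCCO1 | intermediate
18 | 19-(tert-butyldimethylsilyloxy)-13,13-ethylenedioxy-14,15-dinorlabd-8(17)-ene | C=C1CC[C@@H]2[C@](C)(CCC[C@]2(C)CO[Si](C)(C)C(C)(C)C)[C@H]1CCC1(C)OCCO1 | intermediate
19 | 19-(tert-butyldimethylsilyloxy)-14,15-dinorlabd-8(17)-en-13-one | C=C1CC[C@@H]2[C@](C)(CCC[C@]2(C)CO[Si](C)(C)C(C)(C)C)[C@H]1CCC(C)=O | intermediate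
20 | diethyl 19-(tert-butyldimethylsilyloxy)-14,15-dinorlabda-8(17),13(16)-dien-13-yl phosphate | C=C1CC[C@@H]2[C@](C)(CCC[C@]2(C)CO[Si](C)(C)C(C)(C)C)[C@H]1CCC(=C)OP(=O)(OCC)OCC | intermediate (not isolated)
21 | 19-(tert-butyldimethylsilyloxy)-15,16-dinorlabd-8(17)-en-13-yne | C=C1CC[C@@H]2[C@](C)(CCC[C@]2(C)CO[Si](C)(C)C(C)(C)C)[C@H]1CCC#C | intermediate
22 | 4'α-(chloromethoxy)-11'-(triethylsilyloxy)eudesmane | ClCO[C@]1(C)CCC[C@]2(C)CC[C@@H](C(C)(C)O[Si](CC)(CC)CC)C[C@H]21 | intermediate
23 | (13E)-19-(tert-butyldimethylsilyloxy)-14-(dimethylalumanyl)-15-norlabda-8(17),13-diene | C=C1CC[C@@H]2[C@](C)(CCC[C@]2(C)CO[Si](C)(C)C(C)(C)C)[C@H]1CC/C(C)=C/[Al](C)C | intermediate (not isolated)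
24 | lithium butyl(dimethyl)[(13E)-19-(tert-butyldimethylsilyloxy)-15-norlabda-8(17),13-dien-14-yl]alanate | [Li+].C=C1CC[C@@H]2[C@](C)(CCC[C@]2(C)CO[Si](C)(C)C(C)(C)C)[C@H]1CC/C(C)=C/[Al-](C)(C)CCCC | intermediate (not isolated)
25 | 19-O-TBS 15-O-[11'-(triethylsilyloxy)eudesman-4'α-yl] labda-8(17),13E-diene-15,19-diol | C=C1CC[C@@H]2[C@](C)(CCC[C@]2(C)CO[Si](C)(C)C(C)(C)C)[C@H]1CC/C(C)=C/CO[C@]1(C)CCC[C@]2(C)CC[C@@H](C(C)(C)O[Si](CC)(CC)CC)C[C@H]21 | intermediate
26 | 15-O-(11'-hydroxyeudesman-4'α-yl) labda-8(17),13E-diene-15,19-diol | C=C1CC[C@@H]2[C@](C)(CCC[C@]2(C)CO)[C@H]1CC/C(C)=C/CO[C@]1(C)CCC[C@]2(C)CC[C@@H](C(C)(C)O)C[C@H]21 | intermediate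
27 | 15-(11'-hydroxyeudesman-4'α-yloxy)labda-8(17),13E-dien-19-al | C=C1CC[C@@H]2[C@](C)(CCC[C@]2(C)C=O)[C@H]1CC/C(C)=C/CO[C@]1(C)CCC[C@]2(C)CC[C@@H](C(C)(C)O)C[C@H]21 | intermediate
28 | 15-(11'-hydroxyeudesman-4'α-yloxy)labda-8(17),13E-dien-19-oic acid (CNP0156875.1) | C=C1CC[C@@H]2[C@](C)(CCC[C@]2(C)C(=O)O)[C@H]1CC/C(C)=C/CO[C@]1(C)CCC[C@]2(C)CC[C@@H](C(C)(C)O)C[C@H]21 | target

**Totals**

Total step count: 21 (eudesmane branch: steps 1–4 and 17; auxiliary ester: step 8).
Longest linear sequence: 15 steps (5, 6, 7, 9, 10, 11, 12, 13, 14, 15, 16, 18, 19, 20, 21, from geranylacetone 6).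

**Steps most likely to fail, with fallbacks**

Step 10. The auxiliary may give too small a facial bias in the free tertiary radical, the C4 centre may form unselectively, or part of the material may end as an endocyclic alkene. The fallback sets the face and the C4 centre in two separate events. It sets out from bromide 9. The dianion of (+)-8-phenylmenthyl 3-oxobutanoate F1 (from commercial (+)-8-phenylmenthol and 2,2,6-trimethyl-4H-1,3-dioxin-4-one, xylene, 140 °C) is alkylated with 9 to the α-unsubstituted polyene keto ester F2. Mn(OAc)3/Cu(OAc)2 in EtOH then closes both rings. This substrate reacts as its chelated Mn(III) enolate with syn carbonyls, so the ester sits equatorial in the closing chair, and the antipodal auxiliary is therefore the one expected to lead to the same 5α,10β series (added Yb(OTf)3 in CF3CH2OH is an option to tighten the chelate). This should give the bicyclic β-keto ester F3. C-Methylation of F3 (K2CO3, MeI, acetone) from the α face, anti to the axial C10 methyl, should give the 4α-methyl 4β-ester F4. LiAlH4 reduction of F4 comes back to the route at diol 15.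

Step 18. Methyl or butyl transfer from the alanate, or decomposition of the α-chloro ether by the Lewis-acidic aluminium species, may outrun alkenyl transfer. The fallback makes the ether by O-alkylation instead. It sets out from alkyne 21 and alcohol 4. Carboalumination of 21 to alanate 24 as in step 18, then trapping with paraformaldehyde, should give the (13E)-allylic alcohol F5. CBr4/PPh3 converts it to the allylic bromide F6. Williamson etherification of the potassium alkoxide of 4 (KH, 18-crown-6, THF, 0 °C) with F6 comes back to the route at 25.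

Step 17. The tertiary-alkyl chloromethyl ether may ionise and fragment (loss of formaldehyde, elimination towards the eudesmene), or chlorination may be unselective. The fallback reverses the polarity of the C14–C15 bond formation. It sets out from alcohol 4 and alkyne 21. O-Alkylation of 4 (KH, iodomethyl(tributyl)stannane, THF) should give the (tributylstannyl)methyl ether F7. Alkenylalane 23, made from 21 as in step 18, is quenched with iodine to the (13E)-vinyl iodide F8. Stille coupling of F7 with F8 (Pd2(dba)3, tri(2-furyl)phosphine, CuI, NMP, 60 °C) comes back to the route at 25.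

**Further compounds**

F1 | step 10 | (+)-8-phenylmenthyl 3-oxobutanoate | CC(=O)CC(=O)O[C@@H]1[C@@H](C(C)(C)c2ccccc2)CC[C@H](C)C1
F2 | step 10 | (+)-8-phenylmenthyl (6E,10E)-6,10-dimethyl-13-(2-methyl-1,3-dioxolan-2-yl)-3-oxotrideca-6,10-dienoate | O=C(CC(=O)O[C@@H]1[C@@H](C(C)(C)c2ccccc2)CC[C@H](C)C1)CC/C(C)=C/CC/C(C)=C/CCC3(C)OCCO3
F3 | step 10 | (+)-8-phenylmenthyl 13,13-ethylenedioxy-3-oxo-4-demethyl-14,15-dinorlabd-8(17)-en-4-carboxylate (keto form, 4α-ester, 5α-H, 9α-H, 10β-CH3) | C=C1CC[C@@H]2[C@](C)(CCC(=O)[C@H]2C(=O)O[C@@H]3[C@@H](C(C)(C)c4ccccc4)CC[C@H](C)C3)[C@H]1CCC1(C)OCCO1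
F4 | step 10 | (+)-8-phenylmenthyl 13,13-ethylenedioxy-3-oxo-14,15-dinorlabd-8(17)-en-19-oate | C=C1CC[C@@H]2[C@](C)(CCC(=O)[C@]2(C)C(=O)O[C@@H]3[C@@H](C(C)(C)c4ccccc4)CC[C@H](C)C3)[C@H]1CCC1(C)OCCO1
F5 | step 18 | 19-(tert-butyldimethylsilyloxy)labda-8(17),13E-dien-15-ol | C=C1CC[C@@H]2[C@](C)(CCC[C@]2(C)CO[Si](C)(C)C(C)(C)C)[C@H]1CC/C(C)=C/CO
F6 | step 18 | 15-bromo-19-(tert-butyldimethylsilyloxy)labda-8(17),13E-diene | C=C1CC[C@@H]2[C@](C)(CCC[C@]2(C)CO[Si](C)(C)C(C)(C)C)[C@H]1CC/C(C)=C/CBr
F7 | step 17 | 4'α-[(tributylstannyl)methoxy]-11'-(triethylsilyloxy)eudesmane | CCCC[Sn](CCCC)(CCCC)CO[C@]1(C)CCC[C@]2(C)CC[C@@H](C(C)(C)O[Si](CC)(CC)CC)C[C@H]21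
F8 | step 17 | (13E)-19-(tert-butyldimethylsilyloxy)-14-iodo-15-norlabda-8(17),13-diene | C=C1CC[C@@H]2[C@](C)(CCC[C@]2(C)CO[Si](C)(C)C(C)(C)C)[C@H]1CC/C(C)=C/I
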